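**Retrosynthetic overview**
- Target 16 ⇐ 14 by removal of one acetate and five benzyl ethers; no skeletal change.
- 14 ⇐ 13 by closing the flavan pyran ring last through its C2–O1 bond: an enantioselective 6-membered hydroalkoxylation of an ortho-cinnamyl phenol, which sets the only stereocentre.
- 13 ⇐ phenol 10 + aryl vinyl carbinol 12 (Friedel–Crafts ortho-cinnamylation). The 4-hydroxy-2,6-bis(benzyloxy)phenyl ring of 10 is symmetric and has a single free OH para to the flavone, so only the 6-linked flavan can form.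
- 10 ⇐ 3-iodoflavone 4 (from apigenin) + arylzinc from silyl ether 6 (Negishi coupling at flavone C3).
- Ring order: the flavone rings come intact from apigenin, the central arene from 3,5-bis(benzyloxy)phenol, and the flavan pyran ring is formed last.

Assumption: the hindered flavone C3–flavan C6 axis carries no stereodescriptor in the given SMILES, so rotamers about it are carried as mixtures.
Assumption: the sense of induction of the cobalt catalyst in step 7 cannot be predicted from precedent; the (R,R)-complex is written, and the (S,S)-complex is used instead if a first run (chiral HPLC against racemic material) shows the opposite sense.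

**Route**

Step 1
Reactants: 1 apigenin
Product: 2 tri-O-benzylapigenin [5,7-bis(benzyloxy)-2-(4-(benzyloxy)phenyl)-4H-chromen-4-one]
Conditions: BnBr (4.5 equiv), K2CO3 (6 equiv), DMF, 80 °C
Reagents that add atoms: benzyl bromide BrCc1ccccc1
Why: Williamson etherification of all three phenols; the hydrogen-bonded 5-OH reacts last and needs the excess reagent and heat.

Step 2
Reactants: 2 tri-O-benzylapigenin
Product: 4 tri-O-benzyl-3-iodoapigenin [5,7-bis(benzyloxy)-2-(4-(benzyloxy)phenyl)-3-iodo-4H-chromen-4-one], via 3-lithioflavone 3 (not isolated)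
Conditions: LiN(iPr)2 (1.3 equiv), THF, −78 °C; I2 (1.5 equiv), −78 °C to rt
Reagents that add atoms: iodine II
Why: carbonyl-directed deprotonation of the flavone C3–H by the amide base followed by iodinolysis puts iodine at C3, whereas electrophilic iodination would attack C6/C8 of ring A.

Step 3
Reactants: 5 3,5-bis(benzyloxy)phenol
Product: 6 silyl ether [(3,5-bis(benzyloxy)phenoxy)tri(propan-2-yl)silane]
Conditions: iPr3SiCl, imidazole, DMF, rt
Reagents that add atoms: chlorotri(propan-2-yl)silane CC(C)[Si](Cl)(C(C)C)C(C)C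
Why: standard silylation; the bulky, non-coordinating silyloxy group later shields its two neighbouring CH positions from lithiation.

Step 4
Reactants: 6 silyl ether; 4 tri-O-benzyl-3-iodoapigenin
Product: 10 biaryl phenol [3-(2,6-bis(benzyloxy)-4-hydroxyphenyl)-5,7-bis(benzyloxy)-2-(4-(benzyloxy)phenyl)-4H-chromen-4-one], via aryllithium 7 (not isolated), via arylzinc chloride 8 (not isolated), via silyl ether 9 (not isolated)
Conditions: 6 (1.3 equiv), n-BuLi, THF, 0 °C; ZnCl2, 0 °C to rt; 4 (1.0 equiv), Pd2(dba)3 (2.5 mol%), RuPhos (10 mol%), THF/NMP, 65 °C; crude product, Bu4NF, AcOH, THF, 0 °C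
Reagents that add atoms: none
Why: directed ortho-lithiation occurs at the carbon flanked by the two benzyloxy groups, and after transmetalation to zinc a Negishi coupling on zerovalent palladium with a bulky dialkylbiarylphosphine (suited to di-ortho-substituted partners) joins it to the α-iodoenone; fluoride then cleaves the aryl silyl ether.

Step 5
Reactants: 11 4-formylphenyl acetate
Product: 12 racemic carbinol [4-(1-hydroxyprop-2-en-1-yl)phenyl acetate]
Conditions: CH2=CHMgBr (1.05 equiv, aldehyde in excess throughout by slow addition), THF, −78 °C; AcOH quench at −78 °C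
Reagents that add atoms: vinylmagnesium bromide C=C[Mg]Br
Why: Grignard 1,2-addition to the aldehyde is far faster at −78 °C than attack on the aryl acetate; the carbinol centre is racemic and is destroyed in step 6.

Step 6
Reactants: 10 biaryl phenol; 12 racemic carbinol
Product: 13 cinnamyl phenol [4-((1E)-3-{2,4-bis(benzyloxy)-3-[5,7-bis(benzyloxy)-2-(4-(benzyloxy)phenyl)-4-oxo-4H-chromen-3-yl]-6-hydroxyphenyl}prop-1-en-1-yl)phenyl acetate]
Conditions: TsOH·H2O (5 mol%), (CF3)2CHOH/CH2Cl2 1:4, 0 °C, slow addition of 12 (0.95 equiv)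
Reagents that add atoms: none
Why: Friedel–Crafts allylation, in which the acid ionises 12 to a 1-arylallyl cation that the most nucleophilic carbon (ortho to the free OH; para blocked, both ortho sites equivalent) attacks at its unhindered terminus to give the conjugated E-alkene; the acetoxy group keeps the new styrene from protonating, so no racemic ring closure follows.

Step 7
Reactants: 13 cinnamyl phenol
Product: 14 protected (2S)-flavan [4-{(2S)-5,7-bis(benzyloxy)-6-[5,7-bis(benzyloxy)-2-(4-(benzyloxy)phenyl)-4-oxo-4H-chromen-3-yl]-3,4-dihydro-2H-chromen-2-yl}phenyl acetate]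
Conditions: [(R,R)-N,N′-bis(3,5-di-tert-butylsalicylidene)cyclohexane-1,2-diaminato]cobalt, C36H52CoN2O2 (5 mol%), N-fluoro-2,4,6-trimethylpyridinium tetrafluoroborate (1.3 equiv), (Me2SiH)2O (1.3 equiv), PhCF3/acetone, 0 °C, argon
Reagents that add atoms: none
Why: Proposed new method: the divalent cobalt salen complex is oxidised by the N-fluoropyridinium salt and converted by the silane into a trivalent cobalt hydride, which transfers a hydrogen atom to the alkene carbon remote from the aryl group; the benzylic radical is captured and oxidised to a cationic tetravalent benzylcobalt species, and the only free phenol displaces cobalt through a six-membered SN2-like transition state inside the chiral salen pocket, so the C2–O1 bond, the pyran ring and the (2S) centre are made in one event, with the diastereomeric alkylcobalt species equilibrating through the radical so that the faster-closing one is drained, and the roughly electron-neutral 4-acetoxyphenyl group disfavouring escape to a free benzylic cation that would give racemate; the closest known reaction type is cobalt salen-catalysed hydrogen-atom-transfer/radical-polar-crossover hydroalkoxylation of unactivated alkenols to 2-substituted tetrahydrofurans (including enantioselective cases), which to my knowledge has not been shown for a phenol closing onto a 1,2-disubstituted styrene to give a 2-arylchroman.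

Step 8
Reactants: 14 protected (2S)-flavan
Product: 16 target CNP0304187.1 [3-((2S)-5,7-dihydroxy-2-(4-hydroxyphenyl)-3,4-dihydro-2H-chromen-6-yl)-5,7-dihydroxy-2-(4-hydroxyphenyl)-4H-chromen-4-one], via phenol 15 (not isolated)
Conditions: K2CO3 (0.2 equiv), MeOH/THF, 0 °C; AcOH (0.4 equiv); then H2 (1 atm), Pd(OH)2/C, rt
Reagents that add atoms: none
Why: base-catalysed methanolysis of the aryl acetate followed by neutral hydrogenolysis of the five benzyl ethers; the tetrasubstituted flavone alkene and the cyclic benzylic ether survive (as with benzylated catechins), and neither operation touches C2, so the (S) configuration is retained.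

**Compound list**
1 | apigenin | O=c1cc(-c2ccc(O)cc2)oc2cc(O)cc(O)c12 | starting material
2 | tri-O-benzylapigenin, 5,7-bis(benzyloxy)-2-[4-(benzyloxy)phenyl]-4H-chromen-4-one | O=c1cc(-c2ccc(OCc3ccccc3)cc2)oc2cc(OCc3ccccc3)cc(OCc3ccccc3)c12 | intermediate
3 | {5,7-bis(benzyloxy)-2-[4-(benzyloxy)phenyl]-4-oxo-4H-chromen-3-yl}lithium | [Li]c1c(-c2ccc(OCc3ccccc3)cc2)oc2cc(OCc3ccccc3)cc(OCc3ccccc3)c2c1=O | intermediate
4 | 5,7-bis(benzyloxy)-2-[4-(benzyloxy)phenyl]-3-iodo-4H-chromen-4-one | O=c1c(I)c(-c2ccc(OCc3ccccc3)cc2)oc2cc(OCc3ccccc3)cc(OCc3ccccc3)c12 | intermediate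
5 | 3,5-bis(benzyloxy)phenol | Oc1cc(OCc2ccccc2)cc(OCc2ccccc2)c1 | starting material
6 | [3,5-bis(benzyloxy)phenoxy]tri(propan-2-yl)silane | CC(C)[Si](Oc1cc(OCc2ccccc2)cc(OCc2ccccc2)c1)(C(C)C)C(C)C | intermediate
7 | {2,6-bis(benzyloxy)-4-[tri(propan-2-yl)silyloxy]phenyl}lithium | [Li]c1c(OCc2ccccc2)cc(O[Si](C(C)C)(C(C)C)C(C)C)cc1OCc1ccccc1 | intermediate
8 | {2,6-bis(benzyloxy)-4-[tri(propan-2-yl)silyloxy]phenyl}zinc chloride | Cl[Zn]c1c(OCc2ccccc2)cc(O[Si](C(C)C)(C(C)C)C(C)C)cc1OCc1ccccc1 | intermediate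
9 | 3-{2,6-bis(benzyloxy)-4-[tri(propan-2-yl)silyloxy]phenyl}-5,7-bis(benzyloxy)-2-[4-(benzyloxy)phenyl]-4H-chromen-4-one | O=c1c(-c2c(OCc3ccccc3)cc(O[Si](C(C)C)(C(C)C)C(C)C)cc2OCc2ccccc2)c(-c2ccc(OCc3ccccc3)cc2)oc2cc(OCc3ccccc3)cc(OCc3ccccc3)c12 | intermediate
10 | 3-[2,6-bis(benzyloxy)-4-hydroxyphenyl]-5,7-bis(benzyloxy)-2-[4-(benzyloxy)phenyl]-4H-chromen-4-one | O=c1c(-c2c(OCc3ccccc3)cc(O)cc2OCc2ccccc2)c(-c2ccc(OCc3ccccc3)cc2)oc2cc(OCc3ccccc3)cc(OCc3ccccc3)c12 | intermediate
11 | 4-formylphenyl acetate | CC(=O)Oc1ccc(C=O)cc1 | starting material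
12 | 4-(1-hydroxyprop-2-en-1-yl)phenyl acetate, racemic | CC(=O)Oc1ccc(C(O)C=C)cc1 | intermediate
13 | 4-[(1E)-3-{2,4-bis(benzyloxy)-3-[5,7-bis(benzyloxy)-2-(4-(benzyloxy)phenyl)-4-oxo-4H-chromen-3-yl]-6-hydroxyphenyl}prop-1-en-1-yl]phenyl acetate | O=c1c(-c2c(OCc3ccccc3)cc(O)c(C/C=C/c3ccc(OC(C)=O)cc3)c2OCc2ccccc2)c(-c2ccc(OCc3ccccc3)cc2)oc2cc(OCc3ccccc3)cc(OCc3ccccc3)c12 | intermediate
14 | 4-{(2S)-5,7-bis(benzyloxy)-6-[5,7-bis(benzyloxy)-2-(4-(benzyloxy)phenyl)-4-oxo-4H-chromen-3-yl]-3,4-dihydro-2H-chromen-2-yl}phenyl acetate | O=c1c(-c2c(OCc4ccccc4)cc3c(c2OCc2ccccc2)CC[C@@H](c2ccc(OC(C)=O)cc2)O3)c(-c2ccc(OCc3ccccc3)cc2)oc2cc(OCc3ccccc3)cc(OCc3ccccc3)c12 | intermediate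
15 | 5,7-bis(benzyloxy)-3-[(2S)-5,7-bis(benzyloxy)-2-(4-hydroxyphenyl)-3,4-dihydro-2H-chromen-6-yl]-2-[4-(benzyloxy)phenyl]-4H-chromen-4-one | O=c1c(-c2c(OCc4ccccc4)cc3c(c2OCc2ccccc2)CC[C@@H](c2ccc(O)cc2)O3)c(-c2ccc(OCc3ccccc3)cc2)oc2cc(OCc3ccccc3)cc(OCc3ccccc3)c12 | intermediate
16 | 3-[(2S)-5,7-dihydroxy-2-(4-hydroxyphenyl)-3,4-dihydro-2H-chromen-6-yl]-5,7-dihydroxy-2-(4-hydroxyphenyl)-4H-chromen-4-one (CNP0304187.1) | O=c1c(-c2c(O)cc3c(c2O)CC[C@@H](c2ccc(O)cc2)O3)c(-c2ccc(O)cc2)oc2cc(O)cc(O)c12 | target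

**Step count and risk**
Total steps: 8. Longest linear sequence: 6 (steps 1, 2, 4, 6, 7, 8 from apigenin).

Steps most likely to fail:

Step 7 (the new cyclisation; risks are low ee through a free benzylic cation, alkene reduction or isomerisation). The fallback uses known chemistry, sets out from 10 and 12, and returns at 14. Carbinol 12 is oxidised with MnO2 (CH2Cl2, rt) to the aryl vinyl ketone 4-(prop-2-enoyl)phenyl acetate F1, used at once. Acid-catalysed Friedel–Crafts conjugate addition of phenol 10 to F1 (TsOH·H2O, (CF3)2CHOH/CH2Cl2, kept at 0 °C to avoid cyclodehydration) gives the ketone 4-(3-{2,4-bis(benzyloxy)-3-[5,7-bis(benzyloxy)-2-(4-(benzyloxy)phenyl)-4-oxo-4H-chromen-3-yl]-6-hydroxyphenyl}propanoyl)phenyl acetate F2. Noyori transfer hydrogenation with RuCl[(R,R)-TsDPEN](p-cymene) and HCO2H/Et3N gives the carbinol 4-[(1R)-3-{2,4-bis(benzyloxy)-3-[5,7-bis(benzyloxy)-2-(4-(benzyloxy)phenyl)-4-oxo-4H-chromen-3-yl]-6-hydroxyphenyl}-1-hydroxypropyl]phenyl acetate F3. Intramolecular Mitsunobu etherification (PPh3, DIAD, THF, 0 °C) then closes the pyran ring with inversion, so the (R)-alcohol gives (2S)-14.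

Step 4 (hindered coupling; risks are slow transmetalation of the 2,6-dialkoxyarylzinc and benzylic deprotonation during lithiation). The fallback reverses the roles of the partners, sets out from 2 and 6, and returns at 9, which is desilylated to 10 as in step 4. Silyl ether 6 is lithiated as before and quenched with I2 to give the aryl iodide [3,5-bis(benzyloxy)-4-iodophenoxy]tri(propan-2-yl)silane F4. Flavone 2 is zincated at C3, its only acidic ring position, with TMPZnCl·LiCl (THF, rt) to give {5,7-bis(benzyloxy)-2-[4-(benzyloxy)phenyl]-4-oxo-4H-chromen-3-yl}zinc chloride F5. Coupling of F5 with F4 (Pd2(dba)3, SPhos, THF, 65 °C) gives 9; the slow step is now oxidative addition to the hindered iodide rather than transfer of a bulky arylzinc.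

Step 6 (Friedel–Crafts cinnamylation; risks are double alkylation at the second ortho site and oligomerisation of 12). The fallback replaces the cationic alkylation by a sigmatropic route, sets out from 10, and returns at 13. O-Allylation (allyl bromide, K2CO3, acetone) gives the allyl ether 3-[2,6-bis(benzyloxy)-4-(prop-2-en-1-yloxy)phenyl]-5,7-bis(benzyloxy)-2-[4-(benzyloxy)phenyl]-4H-chromen-4-one F6. Aromatic Claisen rearrangement (N,N-diethylaniline, 190 °C) moves exactly one allyl group to an ortho carbon and gives 3-[2,6-bis(benzyloxy)-4-hydroxy-3-(prop-2-en-1-yl)phenyl]-5,7-bis(benzyloxy)-2-[4-(benzyloxy)phenyl]-4H-chromen-4-one F7. Cross-metathesis of F7 with commercial 4-ethenylphenyl acetate (3 equiv; second-generation Grubbs catalyst RuCl2(=CHPh)(H2IMes)(PCy3), CH2Cl2, 40 °C, 1,4-benzoquinone additive) gives the E-alkene 13.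

Further compounds
F1 | step 7 | 4-(prop-2-enoyl)phenyl acetate | C=CC(=O)c1ccc(OC(C)=O)cc1
F2 | step 7 | 4-(3-{2,4-bis(benzyloxy)-3-[5,7-bis(benzyloxy)-2-(4-(benzyloxy)phenyl)-4-oxo-4H-chromen-3-yl]-6-hydroxyphenyl}propanoyl)phenyl acetate | O=c1c(-c2c(OCc3ccccc3)cc(O)c(CCC(=O)c3ccc(OC(C)=O)cc3)c2OCc2ccccc2)c(-c2ccc(OCc3ccccc3)cc2)oc2cc(OCc3ccccc3)cc(OCc3ccccc3)c12
F3 | step 7 | 4-[(1R)-3-{2,4-bis(benzyloxy)-3-[5,7-bis(benzyloxy)-2-(4-(benzyloxy)phenyl)-4-oxo-4H-chromen-3-yl]-6-hydroxyphenyl}-1-hydroxypropyl]phenyl acetate | O=c1c(-c2c(OCc3ccccc3)cc(O)c(CC[C@@H](O)c3ccc(OC(C)=O)cc3)c2OCc2ccccc2)c(-c2ccc(OCc3ccccc3)cc2)oc2cc(OCc3ccccc3)cc(OCc3ccccc3)c12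
F4 | step 4 | [3,5-bis(benzyloxy)-4-iodophenoxy]tri(propan-2-yl)silane | CC(C)[Si](Oc1cc(OCc2ccccc2)c(I)c(OCc2ccccc2)c1)(C(C)C)C(C)C
F5 | step 4 | {5,7-bis(benzyloxy)-2-[4-(benzyloxy)phenyl]-4-oxo-4H-chromen-3-yl}zinc chloride | Cl[Zn]c1c(-c2ccc(OCc3ccccc3)cc2)oc2cc(OCc3ccccc3)cc(OCc3ccccc3)c2c1=O
F6 | step 6 | 3-[2,6-bis(benzyloxy)-4-(prop-2-en-1-yloxy)phenyl]-5,7-bis(benzyloxy)-2-[4-(benzyloxy)phenyl]-4H-chromen-4-one | O=c1c(-c2c(OCc3ccccc3)cc(OCC=C)cc2OCc2ccccc2)c(-c2ccc(OCc3ccccc3)cc2)oc2cc(OCc3ccccc3)cc(OCc3ccccc3)c12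
F7 | step 6 | 3-[2,6-bis(benzyloxy)-4-hydroxy-3-(prop-2-en-1-yl)phenyl]-5,7-bis(benzyloxy)-2-[4-(benzyloxy)phenyl]-4H-chromen-4-one | O=c1c(-c2c(OCc3ccccc3)cc(O)c(CC=C)c2OCc2ccccc2)c(-c2ccc(OCc3ccccc3)cc2)oc2cc(OCc3ccccc3)cc(OCc3ccccc3)c12
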